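**Retrosynthetic overview** (isoflavan numbering: O1, C2, C3, C4, C4a–C8a for rings A and C; primed numbers for ring B)

1. The 3'-prenyl group is disconnected last, to a 2'-O-(1,1-dimethylallyl) ether (aromatic Claisen shift). Ring C is opened at O1–C2 (Mitsunobu closure), and the C8 formyl group is removed (ortho-formylation of the C8a phenol).
2. Structural feature used: the 2'-oxygen of ring B lies four atoms from C4 (O–C2'–C1'–C3–C4). A temporary 2'-O–C4 ether therefore makes the C3–C4 bond the closing bond of a five-membered dihydrofuran ring.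
3. Key disconnection C3–C4: enantioselective intramolecular C–H insertion of the ring B aryldiazoacetate carbenoid (carbene carbon = C3, ester carbon = C2) into the benzylic ether CH2 of ring A (C4). The 2'-O–C4 bond is then cut by hydrogenolysis, which turns C4 into CH2 and frees the 2'-OH.
4. The diazo ester comes from a Mitsunobu ether of 2-bromo-5-methoxyphenol with the ring A benzyl alcohol (8a-O as TBS ether, 7-O as MOM ether), a Reformatsky-type α-arylation and a diazo transfer.
5. Ring order: rings A and B are bought; the temporary dihydrofuran ring is closed in step 7 and opened in step 9; pyran ring C is closed in step 13.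

Key step: step 7

Assumption: Rh2(S-PTTL)4 (dirhodium tetrakis[N-phthaloyl-(S)-tert-leucinate]) is taken to give the (2R,3S) sense of insertion on this substrate; if a first run shows the opposite sense, Rh2(R-PTTL)4 is used under the same conditions.

Remark: O7 is carried as a methoxymethyl ether so that it can be freed with dilute protic acid before the acid-sensitive ortho-prenylphenol exists; the last step is then a reagent-free thermal shift.

**Route**

Step 1
Reactants: 1 2,4-dihydroxy-6-methoxybenzaldehyde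
Product: 2 2-hydroxy-6-methoxy-4-(methoxymethoxy)benzaldehyde
Conditions: MOMCl (1.05 equiv), i-Pr2NEt, CH2Cl2, 0 °C
Reagents that add atoms: chloromethyl methyl ether, COCCl
Why: O-alkylation of a phenol (MOM protection) should occur at the 4-OH, which is para to the formyl group and free, whereas the 2-OH is held in a hydrogen bond to the carbonyl and is much less reactive.

Step 2
Reactants: 2 2-hydroxy-6-methoxy-4-(methoxymethoxy)benzaldehyde
Product: 3 2-[(tert-butyldimethylsilyl)oxy]-6-methoxy-4-(methoxymethoxy)benzaldehyde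
Conditions: TBSCl, imidazole, DMAP (cat.), DMF, rt
Reagents that add atoms: tert-butyldimethylsilyl chloride, CC(C)(C)[Si](C)(C)Cl
Why: Silyl ether formation on the remaining chelated phenol under imidazole catalysis is standard for salicylaldehydes and differentiates O8a (silyl) from O7 (acetal) and O5 (methyl).

Step 3
Reactants: 3 2-[(tert-butyldimethylsilyl)oxy]-6-methoxy-4-(methoxymethoxy)benzaldehyde
Product: 4 {2-[(tert-butyldimethylsilyl)oxy]-6-methoxy-4-(methoxymethoxy)phenyl}methanol
Conditions: NaBH4, THF/MeOH, 0 °C; neutral work-up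
Reagents that add atoms: none
Why: Borohydride reduction of the aryl aldehyde is fast at 0 °C, and the short, cold, non-basic treatment should avoid O-to-O silyl migration to the new benzylic oxygen and acid-induced ionisation of the electron-rich benzyl alcohol.

Step 4
Reactants: 4 {2-[(tert-butyldimethylsilyl)oxy]-6-methoxy-4-(methoxymethoxy)phenyl}methanol; 5 2-bromo-5-methoxyphenol
Product: 6 tert-butyl{2-[(2-bromo-5-methoxyphenoxy)methyl]-3-methoxy-5-(methoxymethoxy)phenoxy}dimethylsilane
Conditions: PPh3, DIAD, THF, 0 °C → rt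
Reagents that add atoms: none
Why: Mitsunobu etherification joins the primary benzylic alcohol, activated as its alkoxyphosphonium ion, to the fairly acidic ortho-bromophenol under neutral conditions that a benzyl halide of this very electron-rich ring would not survive.

Step 5
Reactants: 6 tert-butyl{2-[(2-bromo-5-methoxyphenoxy)methyl]-3-methoxy-5-(methoxymethoxy)phenoxy}dimethylsilane
Product: 7 methyl 2-[2-({2-[(tert-butyldimethylsilyl)oxy]-6-methoxy-4-(methoxymethoxy)phenyl}methoxy)-4-methoxyphenyl]acetate
Conditions: BrCH2CO2Me, Zn dust (TMSCl-activated), THF, rt; then 6, Pd2(dba)3 (2 mol %), XPhos (8 mol %), THF, 65 °C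
Reagents that add atoms: methyl bromoacetate (used as its zinc reagent), COC(=O)CBr
Why: Negishi-type α-arylation of a Reformatsky reagent couples the neutral zinc enolate with the aryl bromide under zerovalent-palladium/biarylphosphine catalysis without added base, so the aryl silyl ether and the labile benzyl aryl ether should be untouched, and the blocked ortho positions of ring A rule out a competing direct arylation.

Step 6
Reactants: 7 methyl 2-[2-({2-[(tert-butyldimethylsilyl)oxy]-6-methoxy-4-(methoxymethoxy)phenyl}methoxy)-4-methoxyphenyl]acetate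
Product: 8 methyl 2-[2-({2-[(tert-butyldimethylsilyl)oxy]-6-methoxy-4-(methoxymethoxy)phenyl}methoxy)-4-methoxyphenyl]-2-diazoacetate
Conditions: 4-acetamidobenzenesulfonyl azide, DBU, anhydrous MeCN, 0 °C → rt
Reagents that add atoms: 4-acetamidobenzenesulfonyl azide, CC(=O)Nc1ccc(cc1)S(=O)(=O)N=[N+]=[N-]
Why: Regitz diazo transfer to the benzylic methylene of an arylacetate with a sulfonyl azide and an amidine base is the standard entry to aryldiazoacetates, and anhydrous conditions keep the aryl silyl ether intact.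

Step 7
Reactants: 8 methyl 2-[2-({2-[(tert-butyldimethylsilyl)oxy]-6-methoxy-4-(methoxymethoxy)phenyl}methoxy)-4-methoxyphenyl]-2-diazoacetate
Product: 9 methyl (2R,3S)-2-{2-[(tert-butyldimethylsilyl)oxy]-6-methoxy-4-(methoxymethoxy)phenyl}-6-methoxy-2,3-dihydro-1-benzofuran-3-carboxylate
Conditions: Rh2(S-PTTL)4 (2 mol %), toluene, −78 → −40 °C, slow addition of 8
Reagents that add atoms: none
Why: Loss of N2 on the divalent-rhodium dimer gives an electrophilic donor–acceptor carbenoid whose carbon (the future C3) lies five atoms from the benzylic ether hydrogens of C4, and a concerted, asynchronous three-centre insertion with hydride-transfer character forms the C3–C4 bond; the closest known reaction is the dirhodium-carboxylate-catalysed enantioselective 1,5 C–H insertion of methyl 2-(benzyloxy)aryldiazoacetates to cis-2-aryl-2,3-dihydrobenzofuran-3-carboxylates. The one new ring, the dihydrofuran ring C3–C1'–C2'–O–C4, closes by 1,5 C–H insertion, the five-membered mode that such carbenoids prefer. C3 (benzofuran C3, S) is fixed by the chiral phthalimido wall of the catalyst, which selects the face of the carbenoid that meets the C–H bond, and C4 (benzofuran C2, R) follows from the transition state that keeps ring A away from the catalyst and cis to the ester. C4 is erased in step 9, so only the C3 sense matters, and any trans isomer of the same C3 configuration would converge there. The step needs insertion to beat oxonium-ylide formation, attack on ring A and carbene dimerisation: the C–H bond is activated by the ether oxygen and by the trioxygenated ring A, both ortho positions of ring A are blocked against aromatic substitution, and slow addition at low temperature keeps the diazo concentration low.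

Step 8
Reactants: 9 methyl (2R,3S)-2-{2-[(tert-butyldimethylsilyl)oxy]-6-methoxy-4-(methoxymethoxy)phenyl}-6-methoxy-2,3-dihydro-1-benzofuran-3-carboxylate
Product: 10 [(2R,3R)-2-{2-[(tert-butyldimethylsilyl)oxy]-6-methoxy-4-(methoxymethoxy)phenyl}-6-methoxy-2,3-dihydro-1-benzofuran-3-yl]methanol
Conditions: i-Bu2AlH (2.5 equiv), CH2Cl2, −78 → −40 °C; aq. potassium sodium tartrate
Reagents that add atoms: none
Why: Ester reduction by a non-basic aluminium hydride at low temperature removes the acidity of C3 before enolisation or retro-oxa-Michael opening can scramble it (the descriptor changes from S to R only because the CIP priorities change).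

Step 9
Reactants: 10 [(2R,3R)-2-{2-[(tert-butyldimethylsilyl)oxy]-6-methoxy-4-(methoxymethoxy)phenyl}-6-methoxy-2,3-dihydro-1-benzofuran-3-yl]methanol
Product: 11 2-[(2R)-1-{2-[(tert-butyldimethylsilyl)oxy]-6-methoxy-4-(methoxymethoxy)phenyl}-3-hydroxypropan-2-yl]-5-methoxyphenol
Conditions: H2 (1 atm), 10% Pd/C, EtOAc, rt
Reagents that add atoms: none
Why: Catalytic hydrogenolysis of the benzylic aryl ether C–O bond is the same C4–O cleavage by which pterocarpans are opened to 2'-hydroxyisoflavans; it turns C4 into CH2, frees the 2'-OH, does not touch C3, and leaves the silyl and MOM ethers intact.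

Step 10
Reactants: 11 2-[(2R)-1-{2-[(tert-butyldimethylsilyl)oxy]-6-methoxy-4-(methoxymethoxy)phenyl}-3-hydroxypropan-2-yl]-5-methoxyphenol; 12 3-chloro-3-methylbut-1-yne
Product: 13 (2R)-3-{2-[(tert-butyldimethylsilyl)oxy]-6-methoxy-4-(methoxymethoxy)phenyl}-2-{4-methoxy-2-[(2-methylbut-3-yn-2-yl)oxy]phenyl}propan-1-ol
Conditions: DBU, CuCl2 (1 mol %), anhydrous MeCN, 0 °C
Reagents that add atoms: none
Why: Copper-catalysed O-propargylation of a phenol with a tertiary propargylic chloride (through a copper acetylide-derived electrophile) should be selective for the only free phenol, because the aliphatic alcohol is not deprotonated by the amidine base.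

Step 11
Reactants: 13 (2R)-3-{2-[(tert-butyldimethylsilyl)oxy]-6-methoxy-4-(methoxymethoxy)phenyl}-2-{4-methoxy-2-[(2-methylbut-3-yn-2-yl)oxy]phenyl}propan-1-ol
Product: 14 3-methoxy-2-[(2R)-3-hydroxy-2-{4-methoxy-2-[(2-methylbut-3-yn-2-yl)oxy]phenyl}propyl]-5-(methoxymethoxy)phenol
Conditions: n-Bu4NF, AcOH (1:1), THF, 0 °C
Reagents that add atoms: none
Why: Fluoride-mediated cleavage of the aryl silyl ether, buffered with acetic acid, frees the C8a phenol without affecting the acetal, the propargyl ether or the alcohol.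

Step 12
Reactants: 14 3-methoxy-2-[(2R)-3-hydroxy-2-{4-methoxy-2-[(2-methylbut-3-yn-2-yl)oxy]phenyl}propyl]-5-(methoxymethoxy)phenol
Product: 16 2-hydroxy-3-[(2R)-3-hydroxy-2-{4-methoxy-2-[(2-methylbut-3-yn-2-yl)oxy]phenyl}propyl]-4-methoxy-6-(methoxymethoxy)benzaldehyde, via ortho-hydroxymethyl phenol 15 (not isolated)
Conditions: MgCl2, Et3N, (CH2O)n, THF, 65 °C; dilute aqueous acid work-up
Reagents that add atoms: paraformaldehyde (as formaldehyde), C=O
Why: Magnesium-mediated ortho-formylation of a phenol (Casnati–Skattebøl type) delivers formaldehyde within the magnesium phenoxide chelate to C8, the only free ortho position of the C8a phenol, and the resulting benzylic alkoxide is oxidised by a second formaldehyde through hydride transfer; ring B has no free phenol and is not formylated.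

Step 13
Reactants: 16 2-hydroxy-3-[(2R)-3-hydroxy-2-{4-methoxy-2-[(2-methylbut-3-yn-2-yl)oxy]phenyl}propyl]-4-methoxy-6-(methoxymethoxy)benzaldehyde
Product: 17 (3R)-5-methoxy-3-{4-methoxy-2-[(2-methylbut-3-yn-2-yl)oxy]phenyl}-7-(methoxymethoxy)-3,4-dihydro-2H-1-benzopyran-8-carbaldehyde
Conditions: PPh3, DIAD, THF, 0 °C → rt
Reagents that add atoms: none
Why: Intramolecular Mitsunobu etherification (6-exo-tet) lets the acidic salicylaldehyde-type phenol displace the activated primary alcohol at C2 and close ring C without touching C3, while the etherified 2'-oxygen cannot compete by closing a dihydrobenzofuran.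

Step 14
Reactants: 17 (3R)-5-methoxy-3-{4-methoxy-2-[(2-methylbut-3-yn-2-yl)oxy]phenyl}-7-(methoxymethoxy)-3,4-dihydro-2H-1-benzopyran-8-carbaldehyde
Product: 18 (3R)-7-hydroxy-5-methoxy-3-{4-methoxy-2-[(2-methylbut-3-yn-2-yl)oxy]phenyl}-3,4-dihydro-2H-1-benzopyran-8-carbaldehyde
Conditions: conc. HCl (cat.), MeOH/THF, rt → 40 °C; aqueous work-up
Reagents that add atoms: none
Why: Acid-catalysed methanolysis of the MOM acetal should be much faster than ionisation of the tertiary propargyl aryl ether, whose cation is destabilised by the alkyne, and at this stage no acid-sensitive prenylphenol is present.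

Step 15
Reactants: 18 (3R)-7-hydroxy-5-methoxy-3-{4-methoxy-2-[(2-methylbut-3-yn-2-yl)oxy]phenyl}-3,4-dihydro-2H-1-benzopyran-8-carbaldehyde
Product: 19 (3R)-7-hydroxy-5-methoxy-3-{4-methoxy-2-[(2-methylbut-3-en-2-yl)oxy]phenyl}-3,4-dihydro-2H-1-benzopyran-8-carbaldehyde
Conditions: H2 (1 atm), Pd/CaCO3 poisoned with Pb(OAc)2, quinoline, EtOAc, rt
Reagents that add atoms: none
Why: Lindlar semihydrogenation reduces the terminal alkyne to the alkene and should stop there, leaving the aryl aldehyde and the free phenol untouched.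

Step 16
Reactants: 19 (3R)-7-hydroxy-5-methoxy-3-{4-methoxy-2-[(2-methylbut-3-en-2-yl)oxy]phenyl}-3,4-dihydro-2H-1-benzopyran-8-carbaldehyde
Product: 21 (3R)-7-hydroxy-3-[2-hydroxy-4-methoxy-3-(3-methylbut-2-en-1-yl)phenyl]-5-methoxy-3,4-dihydro-2H-1-benzopyran-8-carbaldehyde, via cyclohexadienone 20 (not isolated)
Conditions: N,N-diethylaniline, 130 °C
Reagents that add atoms: none
Why: Aromatic Claisen rearrangement ([3,3]-sigmatropic shift) of the 1,1-dimethylallyl aryl ether transfers the allyl unit with inversion to C3', the only unsubstituted ortho carbon, and enolisation of the dienone gives the 3'-prenyl-2'-phenol irreversibly, whereas a shift to the substituted C1' can only revert; no reagent is present, so C3 is not touched.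

**Compound list**

1 | 2,4-dihydroxy-6-methoxybenzaldehyde | COc1cc(O)cc(O)c1C=O | starting material
2 | 2-hydroxy-6-methoxy-4-(methoxymethoxy)benzaldehyde | COCOc1cc(O)c(C=O)c(OC)c1 | intermediate
3 | 2-[(tert-butyldimethylsilyl)oxy]-6-methoxy-4-(methoxymethoxy)benzaldehyde | COCOc1cc(OC)c(C=O)c(O[Si](C)(C)C(C)(C)C)c1 | intermediate
4 | {2-[(tert-butyldimethylsilyl)oxy]-6-methoxy-4-(methoxymethoxy)phenyl}methanol | COCOc1cc(OC)c(CO)c(O[Si](C)(C)C(C)(C)C)c1 | intermediate
5 | 2-bromo-5-methoxyphenol | COc1ccc(Br)c(O)c1 | starting material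
6 | tert-butyl{2-[(2-bromo-5-methoxyphenoxy)methyl]-3-methoxy-5-(methoxymethoxy)phenoxy}dimethylsilane | COc1ccc(Br)c(OCc2c(OC)cc(OCOC)cc2O[Si](C)(C)C(C)(C)C)c1 | intermediate
7 | methyl 2-[2-({2-[(tert-butyldimethylsilyl)oxy]-6-methoxy-4-(methoxymethoxy)phenyl}methoxy)-4-methoxyphenyl]acetate | COC(=O)Cc1ccc(OC)cc1OCc1c(OC)cc(OCOC)cc1O[Si](C)(C)C(C)(C)C | intermediate
8 | methyl 2-[2-({2-[(tert-butyldimethylsilyl)oxy]-6-methoxy-4-(methoxymethoxy)phenyl}methoxy)-4-methoxyphenyl]-2-diazoacetate | COC(=O)C(=[N+]=[N-])c1ccc(OC)cc1OCc1c(OC)cc(OCOC)cc1O[Si](C)(C)C(C)(C)C | intermediate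
9 | methyl (2R,3S)-2-{2-[(tert-butyldimethylsilyl)oxy]-6-methoxy-4-(methoxymethoxy)phenyl}-6-methoxy-2,3-dihydro-1-benzofuran-3-carboxylate | COC(=O)[C@H]1c2ccc(OC)cc2O[C@H]1c1c(OC)cc(OCOC)cc1O[Si](C)(C)C(C)(C)C | intermediate
10 | [(2R,3R)-2-{2-[(tert-butyldimethylsilyl)oxy]-6-methoxy-4-(methoxymethoxy)phenyl}-6-methoxy-2,3-dihydro-1-benzofuran-3-yl]methanol | OC[C@H]1c2ccc(OC)cc2O[C@H]1c1c(OC)cc(OCOC)cc1O[Si](C)(C)C(C)(C)C | intermediate
11 | 2-[(2R)-1-{2-[(tert-butyldimethylsilyl)oxy]-6-methoxy-4-(methoxymethoxy)phenyl}-3-hydroxypropan-2-yl]-5-methoxyphenol | OC[C@H](Cc1c(OC)cc(OCOC)cc1O[Si](C)(C)C(C)(C)C)c1ccc(OC)cc1O | intermediate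
12 | 3-chloro-3-methylbut-1-yne | CC(C)(Cl)C#C | starting material
13 | (2R)-3-{2-[(tert-butyldimethylsilyl)oxy]-6-methoxy-4-(methoxymethoxy)phenyl}-2-{4-methoxy-2-[(2-methylbut-3-yn-2-yl)oxy]phenyl}propan-1-ol | OC[C@H](Cc1c(OC)cc(OCOC)cc1O[Si](C)(C)C(C)(C)C)c1ccc(OC)cc1OC(C)(C)C#C | intermediate
14 | 3-methoxy-2-[(2R)-3-hydroxy-2-{4-methoxy-2-[(2-methylbut-3-yn-2-yl)oxy]phenyl}propyl]-5-(methoxymethoxy)phenol | OC[C@H](Cc1c(OC)cc(OCOC)cc1O)c1ccc(OC)cc1OC(C)(C)C#C | intermediate
15 | 2-(hydroxymethyl)-6-[(2R)-3-hydroxy-2-{4-methoxy-2-[(2-methylbut-3-yn-2-yl)oxy]phenyl}propyl]-5-methoxy-3-(methoxymethoxy)phenol | OC[C@H](Cc1c(OC)cc(OCOC)c(CO)c1O)c1ccc(OC)cc1OC(C)(C)C#C | intermediate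
16 | 2-hydroxy-3-[(2R)-3-hydroxy-2-{4-methoxy-2-[(2-methylbut-3-yn-2-yl)oxy]phenyl}propyl]-4-methoxy-6-(methoxymethoxy)benzaldehyde | OC[C@H](Cc1c(OC)cc(OCOC)c(C=O)c1O)c1ccc(OC)cc1OC(C)(C)C#C | intermediate
17 | (3R)-5-methoxy-3-{4-methoxy-2-[(2-methylbut-3-yn-2-yl)oxy]phenyl}-7-(methoxymethoxy)-3,4-dihydro-2H-1-benzopyran-8-carbaldehyde | COc1ccc([C@@H]2COc3c(C=O)c(OCOC)cc(OC)c3C2)c(OC(C)(C)C#C)c1 | intermediate
18 | (3R)-7-hydroxy-5-methoxy-3-{4-methoxy-2-[(2-methylbut-3-yn-2-yl)oxy]phenyl}-3,4-dihydro-2H-1-benzopyran-8-carbaldehyde | COc1ccc([C@@H]2COc3c(C=O)c(O)cc(OC)c3C2)c(OC(C)(C)C#C)c1 | intermediate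
19 | (3R)-7-hydroxy-5-methoxy-3-{4-methoxy-2-[(2-methylbut-3-en-2-yl)oxy]phenyl}-3,4-dihydro-2H-1-benzopyran-8-carbaldehyde | COc1ccc([C@@H]2COc3c(C=O)c(O)cc(OC)c3C2)c(OC(C)(C)C=C)c1 | intermediate
20 | (3R)-7-hydroxy-5-methoxy-3-[4-methoxy-5-(3-methylbut-2-en-1-yl)-6-oxocyclohexa-1,3-dien-1-yl]-3,4-dihydro-2H-1-benzopyran-8-carbaldehyde (ring carbon bearing the prenyl group not defined) | COC1=CC=C([C@@H]2COc3c(C=O)c(O)cc(OC)c3C2)C(=O)C1CC=C(C)C | intermediate
21 | (3R)-7-hydroxy-3-[2-hydroxy-4-methoxy-3-(3-methylbut-2-en-1-yl)phenyl]-5-methoxy-3,4-dihydro-2H-1-benzopyran-8-carbaldehyde | COc1ccc([C@@H]2COc3c(C=O)c(O)cc(OC)c3C2)c(O)c1CC=C(C)C | target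

**Step count**

Total steps: 16. Longest linear sequence: 16 steps (1 → 21); compounds 5 and 12 enter in single convergent steps.

**Steps most likely to fail**

1. Step 7. Enantiofacial control at C3 may be insufficient, either because hydride transfer from the very electron-rich C4 runs ahead of C–C bond formation or because the doubly ortho-substituted ring A fits the catalyst pocket poorly. The fallback moves stereocontrol from the catalyst to a covalently bound auxiliary, with separation of diastereomers. Setting out from 7, the methyl ester is cleaved with Me3SnOH (ClCH2CH2Cl, 80 °C) to the carboxylic acid F1. This is esterified (EDC·HCl, DMAP, CH2Cl2) with (2S)-2-hydroxy-1-(pyrrolidin-1-yl)propan-1-one to the lactamide ester F2 (the lactamide antipode is chosen to match; the S form is drawn). Diazo transfer as in step 6 gives the diazo ester F3. Insertion with Rh2(DOSP)4 (used as whichever enantiomer reinforces the auxiliary in setting the 3S centre) in CH2Cl2 should give the dihydrobenzofuran ester F4 as chromatographically separable diastereomers; the one with the (3S) ring carbon is taken on whatever its C2 configuration. LiBH4 in THF removes the auxiliary and gives the alcohol F5, and hydrogenolysis as in step 9 brings the material back to the route at 11.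

2. Step 4. The activated benzyl alcohol may ionise to a trioxygenated benzyl cation that alkylates carbon (ring positions of the phenol or of a second molecule of 4) or the hydrazide instead of the phenol oxygen. The fallback is a Williamson etherification with a pre-formed phenoxide. Setting out from 4, MsCl and Et3N in CH2Cl2 at −30 °C give the benzylic chloride F6, which is used cold and crude and added to the sodium salt of 5 (NaH, DMF, 0 °C); this returns to the route at 6.

3. Step 12. The free primary alcohol and the very electron-rich ring may divert formaldehyde into hemiformals and diarylmethanes, so that formylation stalls. The fallback separates C–C bond formation from oxidation. Setting out from 14, PhB(OH)2, (CH2O)n and catalytic propionic acid in refluxing toluene (water removal) give the benzodioxaborin F7 by boron-templated ortho-hydroxymethylation. Exchange with propane-1,3-diol releases 15, which is isolated in this variant, and MnO2 in CH2Cl2 oxidises only the benzylic alcohol, returning to the route at 16.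

**Further compounds**

F1 | step 7 | 2-[2-({2-[(tert-butyldimethylsilyl)oxy]-6-methoxy-4-(methoxymethoxy)phenyl}methoxy)-4-methoxyphenyl]acetic acid | OC(=O)Cc1ccc(OC)cc1OCc1c(OC)cc(OCOC)cc1O[Si](C)(C)C(C)(C)C
F2 | step 7 | (2S)-1-oxo-1-(pyrrolidin-1-yl)propan-2-yl 2-[2-({2-[(tert-butyldimethylsilyl)oxy]-6-methoxy-4-(methoxymethoxy)phenyl}methoxy)-4-methoxyphenyl]acetate | C[C@H](OC(=O)Cc1ccc(OC)cc1OCc1c(OC)cc(OCOC)cc1O[Si](C)(C)C(C)(C)C)C(=O)N1CCCC1
F3 | step 7 | (2S)-1-oxo-1-(pyrrolidin-1-yl)propan-2-yl 2-[2-({2-[(tert-butyldimethylsilyl)oxy]-6-methoxy-4-(methoxymethoxy)phenyl}methoxy)-4-methoxyphenyl]-2-diazoacetate | C[C@H](OC(=O)C(=[N+]=[N-])c1ccc(OC)cc1OCc1c(OC)cc(OCOC)cc1O[Si](C)(C)C(C)(C)C)C(=O)N1CCCC1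
F4 | step 7 | (2S)-1-oxo-1-(pyrrolidin-1-yl)propan-2-yl (3S)-2-{2-[(tert-butyldimethylsilyl)oxy]-6-methoxy-4-(methoxymethoxy)phenyl}-6-methoxy-2,3-dihydro-1-benzofuran-3-carboxylate (C2 not defined) | C[C@H](OC(=O)[C@H]1c2ccc(OC)cc2OC1c1c(OC)cc(OCOC)cc1O[Si](C)(C)C(C)(C)C)C(=O)N1CCCC1
F5 | step 7 | [(3R)-2-{2-[(tert-butyldimethylsilyl)oxy]-6-methoxy-4-(methoxymethoxy)phenyl}-6-methoxy-2,3-dihydro-1-benzofuran-3-yl]methanol (C2 not defined; the 2R isomer is 10) | OC[C@H]1c2ccc(OC)cc2OC1c1c(OC)cc(OCOC)cc1O[Si](C)(C)C(C)(C)C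
F6 | step 4 | tert-butyl[2-(chloromethyl)-3-methoxy-5-(methoxymethoxy)phenoxy]dimethylsilane | COCOc1cc(OC)c(CCl)c(O[Si](C)(C)C(C)(C)C)c1
F7 | step 12 | (2R)-3-[7-methoxy-5-(methoxymethoxy)-2-phenyl-4H-1,3,2-benzodioxaborin-8-yl]-2-{4-methoxy-2-[(2-methylbut-3-yn-2-yl)oxy]phenyl}propan-1-ol | OC[C@H](Cc1c(OC)cc(OCOC)c2COB(c3ccccc3)Oc12)c1ccc(OC)cc1OC(C)(C)C#C
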